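Cuts: the six O–Si bonds first. Then C2–C3 of ring C, which leaves a ring A diazomethyl ketone (C3=N2 on the C4 carbonyl) whose O1 carries ring B as a benzyl ether. Then C3=N2 (back to an acetyl group), C8–C1'' (side chain), O1–C2 (benzyl ether) and C8–I.
Enabling feature: C2 is bonded both to O1 and to C1' of the trioxygenated ring B, so in the open form its two C–H bonds are activated twice over. The path C3–C4–C4a–C8a–O1–C2 places them one six-membered ring away from a carbene at C3.
Forward order: rings A and B are bought (phloroacetophenone, 2,4,6-trihydroxybenzaldehyde). O1–C2 is made by Mitsunobu etherification, the chain is joined at C8 by Negishi coupling, the acetyl group is turned into the diazoketone, and ring C closes last.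
Stereochemistry: C2'' comes from an Evans deconjugative prenylation on (S)-4-benzyloxazolidin-2-one, which gives (S)-lavandulol, later hydrated at its isopropenyl group. C2 comes from the chiral dirhodium carboxylate, and C2'' makes any C2 epimer a separable diastereomer.
Protection: all six hydroxyl groups travel as silyl ethers, so one buffered fluoride step ends the route without the acid or base that would open ring C or ionise the tertiary alcohol.

Key step: step 14

Assumption: the sense of induction of Rh2(PTTL)4 at C2 cannot be derived with certainty for this substrate. The enantiomer of the catalyst is chosen, by a model run, so that (2S)-24 is formed.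

Step 1
Reactants: 1 (S)-4-benzyloxazolidin-2-one; 2 3-methylbut-2-enoyl chloride
Product: 4 (S)-4-benzyl-3-(3-methylbut-2-enoyl)oxazolidin-2-one, via N-lithio oxazolidinone 3 (not isolated)
Conditions: n-BuLi, THF, −78 °C; then 2, −78 → 0 °C
Reagents that add atoms: none
Why: N-Acylation of a lithiated Evans oxazolidinone with an acid chloride is routine, the low temperature keeps the unsaturated acid chloride from forming a vinylketene, and the auxiliary stereocentre is not involved.

Step 2
Reactants: 4 (S)-4-benzyl-3-(3-methylbut-2-enoyl)oxazolidin-2-one; 5 1-bromo-3-methylbut-2-ene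
Product: 7 (S)-4-benzyl-3-[(2S)-5-methyl-2-(prop-1-en-2-yl)hex-4-enoyl]oxazolidin-2-one, via sodium dienolate 6 (not isolated)
Conditions: NaN(SiMe3)2, THF, −78 °C; then 5, −78 → −40 °C
Reagents that add atoms: none
Why: Evans asymmetric alkylation in its deconjugative variant: the base removes a γ-methyl proton, the sodium-chelated (Z)-dienolate 6 reacts with the allylic bromide at its α-carbon on the face opposite the benzyl group, and this sets the future C2'' as (2S) in the acyl chain, the arrangement that reads (R) once CH2–aryl and CMe2OH replace the carbonyl and isopropenyl groups.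

Step 3
Reactants: 7 (S)-4-benzyl-3-[(2S)-5-methyl-2-(prop-1-en-2-yl)hex-4-enoyl]oxazolidin-2-one
Product: 8 (S)-lavandulol, that is (2S)-5-methyl-2-(prop-1-en-2-yl)hex-4-en-1-ol
Conditions: LiBH4, MeOH (1 equiv), Et2O, 0 °C
Reagents that add atoms: none
Why: Reductive removal of the auxiliary (hydride attack at the exocyclic imide carbonyl) gives the primary alcohol without a base strong enough to conjugate the β,γ-alkene or epimerise the α-carbon, and the auxiliary is recovered.

Step 4
Reactants: 8 (S)-lavandulol
Product: 9 (3R)-3-(hydroxymethyl)-2,6-dimethylhept-5-en-2-ol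
Conditions: Co(acac)2 (10 mol %), PhSiH3 (1.2 equiv), O2 (1 atm), THF, 0 °C → rt
Reagents that add atoms: dioxygen, O=O
Why: Mukaiyama hydration: the cobalt hydride formed from Co(acac)2 and the silane transfers a hydrogen atom faster to the open CH2 terminus of the 1,1-disubstituted alkene than to the trisubstituted one, the tertiary radical can reach the second alkene only through a four-membered or 5-endo closure and is instead trapped by O2 and reduced, so a limited charge of silane should give the Markovnikov monohydrate with C2'' untouched.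

Step 5
Reactants: 9 (3R)-3-(hydroxymethyl)-2,6-dimethylhept-5-en-2-ol
Product: 10 (3S)-3-(iodomethyl)-2,6-dimethylhept-5-en-2-ol
Conditions: I2, PPh3, imidazole, CH2Cl2, 0 °C → rt
Reagents that add atoms: iodine, [I][I]
Why: Appel-type iodination: only the primary hydroxyl gives an alkoxyphosphonium ion open to SN2 attack by iodide, while the tertiary hydroxyl is too hindered to react and oxetane closure is slow (the descriptor changes only because CH2I outranks CMe2OH).

Step 6
Reactants: 10 (3S)-3-(iodomethyl)-2,6-dimethylhept-5-en-2-ol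
Product: 11 triethyl{[(3S)-3-(iodomethyl)-2,6-dimethylhept-5-en-2-yl]oxy}silane
Conditions: TESOTf, 2,6-lutidine, CH2Cl2, −78 → 0 °C
Reagents that add atoms: triethylsilyl trifluoromethanesulfonate, CC[Si](CC)(CC)OS(=O)(=O)C(F)(F)F
Why: Silylation of a tertiary alcohol with a silyl triflate and a hindered pyridine base is standard, and the triethylsilyl ether removes the O–H bond that would otherwise quench the organozinc reagent of step 12 and the carbene of step 14.

Step 7
Reactants: 12 2,4,6-trihydroxybenzaldehyde
Product: 13 2,4,6-tris(tert-butyldimethylsilyloxy)benzaldehyde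
Conditions: TBSCl (3.6 equiv), imidazole, DMF, rt
Reagents that add atoms: tert-butyldimethylsilyl chloride, CC(C)(C)[Si](C)(C)Cl
Why: Standard silyl ether formation with imidazole catalysis, in which an excess of reagent in DMF also silylates the two hydroxyl groups that are hydrogen-bonded to the formyl group.

Step 8
Reactants: 13 2,4,6-tris(tert-butyldimethylsilyloxy)benzaldehyde
Product: 14 [2,4,6-tris(tert-butyldimethylsilyloxy)phenyl]methanol
Conditions: NaBH4, THF–MeOH, −10 °C
Reagents that add atoms: none
Why: Borohydride reduction of an aryl aldehyde, in which the cold protic medium protonates the benzylic alkoxide at once and so holds back aryl-to-benzyl O-to-O silyl migration.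

Step 9
Reactants: 15 1-(2,4,6-trihydroxyphenyl)ethanone
Product: 16 1-[2-hydroxy-4,6-bis(triisopropylsilyloxy)phenyl]ethanone
Conditions: TIPSCl (2.1 equiv), imidazole, DMF, 0 °C → rt
Reagents that add atoms: triisopropylsilyl chloride, CC(C)[Si](Cl)(C(C)C)C(C)C
Why: Selective silylation of phloroacetophenone: the para hydroxyl and one of the two equivalent ortho hydroxyls react, whereas the last one is locked in a hydrogen bond to the acetyl carbonyl and crowded by it, so the bulky chlorosilane should stop at the bis-ether and leave free the oxygen that becomes O1.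

Step 10
Reactants: 16 1-[2-hydroxy-4,6-bis(triisopropylsilyloxy)phenyl]ethanone
Product: 17 1-[2-hydroxy-3-iodo-4,6-bis(triisopropylsilyloxy)phenyl]ethanone
Conditions: NIS, MeCN, 0 °C, dark
Reagents that add atoms: N-iodosuccinimide, O=C1CCC(=O)N1I
Why: Electrophilic aromatic iodination: the free phenol directs ortho to C3 of the acetophenone (the future C8), and the only other open position lies between two triisopropylsilyl ethers and is shielded.

Step 11
Reactants: 17 1-[2-hydroxy-3-iodo-4,6-bis(triisopropylsilyloxy)phenyl]ethanone; 14 [2,4,6-tris(tert-butyldimethylsilyloxy)phenyl]methanol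
Product: 18 1-{3-iodo-4,6-bis(triisopropylsilyloxy)-2-[2,4,6-tris(tert-butyldimethylsilyloxy)benzyloxy]phenyl}ethanone
Conditions: PPh3, DIAD, toluene, 0 °C → rt; chromatography on Et3N-deactivated silica
Reagents that add atoms: none
Why: Mitsunobu etherification: the phenol of 17, made more acidic by the ortho acyl group and the ortho iodine, protonates the betaine and its phenoxide displaces the oxyphosphonium group from the primary benzylic carbon under neutral conditions, while C-alkylation is blocked because the only free ring A carbon lies between two triisopropylsilyl ethers.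

Step 12
Reactants: 11 triethyl{[(3S)-3-(iodomethyl)-2,6-dimethylhept-5-en-2-yl]oxy}silane; 18 1-{3-iodo-4,6-bis(triisopropylsilyloxy)-2-[2,4,6-tris(tert-butyldimethylsilyloxy)benzyloxy]phenyl}ethanone
Product: 20 1-{3-[(2R)-5-methyl-2-(2-triethylsilyloxypropan-2-yl)hex-4-en-1-yl]-4,6-bis(triisopropylsilyloxy)-2-[2,4,6-tris(tert-butyldimethylsilyloxy)benzyloxy]phenyl}ethanone, via alkylzinc iodide 19 (not isolated)
Conditions: Zn dust, LiCl, THF, 40 °C; then 18, Pd(OAc)2 (5 mol %), SPhos (10 mol %), THF, rt → 45 °C
Reagents that add atoms: none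
Why: Negishi coupling: direct zinc insertion gives the LiCl-solubilised primary alkylzinc iodide 19 without touching C2'', the bulky electron-rich biarylphosphine on zerovalent palladium speeds oxidative addition at the doubly ortho-substituted iodide and reductive elimination ahead of β-hydride elimination, and the methyl ketone, the alkene and the silyl ethers all tolerate an organozinc reagent.

Step 13
Reactants: 20 1-{3-[(2R)-5-methyl-2-(2-triethylsilyloxypropan-2-yl)hex-4-en-1-yl]-4,6-bis(triisopropylsilyloxy)-2-[2,4,6-tris(tert-butyldimethylsilyloxy)benzyloxy]phenyl}ethanone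
Product: 23 2-diazo-1-{3-[(2R)-5-methyl-2-(2-triethylsilyloxypropan-2-yl)hex-4-en-1-yl]-4,6-bis(triisopropylsilyloxy)-2-[2,4,6-tris(tert-butyldimethylsilyloxy)benzyloxy]phenyl}ethanone, via lithium enolate 21 (not isolated), via trifluoroacetyl ketone 22 (not isolated)
Conditions: LiN(SiMe3)2, THF, −78 °C; CF3CO2CH2CF3, −78 °C; aq NH4Cl; then MsN3, Et3N, H2O (1 equiv), MeCN, rt
Reagents that add atoms: methanesulfonyl azide, CS(=O)(=O)N=[N+]=[N-]
Why: Detrifluoroacetylative diazo transfer (a Regitz-type diazo transfer): the kinetic lithium enolate 21 of the only enolisable position is C-acylated to the activated 1,3-diketone 22, which takes up N2 from the sulfonyl azide and gives up its trifluoroacetyl group to it, a sequence that avoids both a hindered 2,6-disubstituted benzoic acid and diazomethane and leaves the silyl ethers and the acid-sensitive benzyl ether alone.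

Step 14
Reactants: 23 2-diazo-1-{3-[(2R)-5-methyl-2-(2-triethylsilyloxypropan-2-yl)hex-4-en-1-yl]-4,6-bis(triisopropylsilyloxy)-2-[2,4,6-tris(tert-butyldimethylsilyloxy)benzyloxy]phenyl}ethanone
Product: 24 (2S)-8-[(2R)-5-methyl-2-(2-triethylsilyloxypropan-2-yl)hex-4-en-1-yl]-5,7-bis(triisopropylsilyloxy)-2-[2,4,6-tris(tert-butyldimethylsilyloxy)phenyl]chroman-4-one
Conditions: the appropriate enantiomer of Rh2(PTTL)4 (dirhodium tetrakis[N-phthaloyl-tert-leucinate], 2 mol %), PhCF3, 4 Å MS, 0 °C, slow addition of 23
Reagents that add atoms: none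
Why: Loss of N2 from 23 on the divalent rhodium carboxylate gives an electrophilic rhodium carbene at C3, which takes up one of the two O1–CH2–aryl hydrogens through a concerted three-centre transition state with hydride-transfer character while the C2–C3 bond forms. The closest known reaction type is the dirhodium-carboxylate-catalysed intramolecular C–H insertion of ortho-alkoxyaryl diazoketones, which gives chroman-4-ones. Ring C closes by 1,6-insertion (six-membered transition state through C3, C4, C4a, C8a, O1 and C2), because the atom in the usual 1,5-position is O1 and bears no hydrogen. C2 is set by the chiral pocket of the four N-phthaloyl-tert-leucinate ligands, which tells the two benzylic hydrogens apart; C2'' is too remote to steer the event but makes any (2R) product a diastereomer that chromatography removes. The step needs C–H insertion to beat attack of O1 on the carbene (oxonium ylide, then [1,2]-benzyl shift to a 2-benzylbenzofuran-3-one): O1 is a poor donor because it is conjugated with the C4 acyl group through ring A and is flanked by that group and the C8 chain, silyl ethers make ring B a weaker migrating group than alkyl ethers would, and the bulky ligands, the low temperature and the non-coordinating solvent disfavour the charge-separated ylide. O5 carries a triisopropylsilyl group that offers neither an activated C–H bond within reach nor an accessible lone pair, and the C4''=C5'' alkene could react only through a nine-membered ring.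

Step 15
Reactants: 24 (2S)-8-[(2R)-5-methyl-2-(2-triethylsilyloxypropan-2-yl)hex-4-en-1-yl]-5,7-bis(triisopropylsilyloxy)-2-[2,4,6-tris(tert-butyldimethylsilyloxy)phenyl]chroman-4-one
Product: 25 (2S)-5,7-dihydroxy-8-[(2R)-2-(2-hydroxypropan-2-yl)-5-methylhex-4-en-1-yl]-2-(2,4,6-trihydroxyphenyl)chroman-4-one
Conditions: HF·pyridine, pyridine, THF, 0 °C → rt
Reagents that add atoms: none
Why: Fluoride-driven cleavage of all six Si–O bonds in a pyridine-buffered, weakly acidic medium: no phenoxide builds up, so ring C should not open to the chalcone and C2 should hold, and the medium is too mild to ionise the tertiary alcohol or protonate the alkene.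

Compound list
1 | (S)-4-benzyloxazolidin-2-one | O=C1OC[C@H](Cc2ccccc2)N1 | starting material
2 | 3-methylbut-2-enoyl chloride | CC(C)=CC(=O)Cl | starting material
3 | N-lithio-(S)-4-benzyloxazolidin-2-one | [Li]N1C(=O)OC[C@@H]1Cc1ccccc1 | intermediate
4 | (S)-4-benzyl-3-(3-methylbut-2-enoyl)oxazolidin-2-one | CC(C)=CC(=O)N1C(=O)OC[C@@H]1Cc1ccccc1 | intermediate
5 | 1-bromo-3-methylbut-2-ene | CC(C)=CCBr | starting material
6 | sodium (Z)-dienolate of 4 | C=C(C)/C=C(\[O-])N1C(=O)OC[C@@H]1Cc1ccccc1.[Na+] | intermediate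
7 | (S)-4-benzyl-3-[(2S)-5-methyl-2-(prop-1-en-2-yl)hex-4-enoyl]oxazolidin-2-one | CC(C)=CC[C@H](C(=O)N1C(=O)OC[C@@H]1Cc1ccccc1)C(C)=C | intermediate
8 | (S)-lavandulol, (2S)-5-methyl-2-(prop-1-en-2-yl)hex-4-en-1-ol | CC(C)=CC[C@H](CO)C(C)=C | intermediate
9 | (3R)-3-(hydroxymethyl)-2,6-dimethylhept-5-en-2-ol | CC(C)=CC[C@H](CO)C(C)(C)O | intermediate
10 | (3S)-3-(iodomethyl)-2,6-dimethylhept-5-en-2-ol | CC(C)=CC[C@H](CI)C(C)(C)O | intermediate
11 | triethyl{[(3S)-3-(iodomethyl)-2,6-dimethylhept-5-en-2-yl]oxy}silane | CC(C)=CC[C@H](CI)C(C)(C)O[Si](CC)(CC)CC | intermediate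
12 | 2,4,6-trihydroxybenzaldehyde | O=Cc1c(O)cc(O)cc1O | starting material
13 | 2,4,6-tris(tert-butyldimethylsilyloxy)benzaldehyde | O=Cc1c(O[Si](C)(C)C(C)(C)C)cc(O[Si](C)(C)C(C)(C)C)cc1O[Si](C)(C)C(C)(C)C | intermediate
14 | [2,4,6-tris(tert-butyldimethylsilyloxy)phenyl]methanol | OCc1c(O[Si](C)(C)C(C)(C)C)cc(O[Si](C)(C)C(C)(C)C)cc1O[Si](C)(C)C(C)(C)C | intermediate
15 | 1-(2,4,6-trihydroxyphenyl)ethanone | CC(=O)c1c(O)cc(O)cc1O | starting material
16 | 1-[2-hydroxy-4,6-bis(triisopropylsilyloxy)phenyl]ethanone | CC(=O)c1c(O)cc(O[Si](C(C)C)(C(C)C)C(C)C)cc1O[Si](C(C)C)(C(C)C)C(C)C | intermediate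
17 | 1-[2-hydroxy-3-iodo-4,6-bis(triisopropylsilyloxy)phenyl]ethanone | CC(=O)c1c(O)c(I)c(O[Si](C(C)C)(C(C)C)C(C)C)cc1O[Si](C(C)C)(C(C)C)C(C)C | intermediate
18 | 1-{3-iodo-4,6-bis(triisopropylsilyloxy)-2-[2,4,6-tris(tert-butyldimethylsilyloxy)benzyloxy]phenyl}ethanone | CC(=O)c1c(OCc2c(O[Si](C)(C)C(C)(C)C)cc(O[Si](C)(C)C(C)(C)C)cc2O[Si](C)(C)C(C)(C)C)c(I)c(O[Si](C(C)C)(C(C)C)C(C)C)cc1O[Si](C(C)C)(C(C)C)C(C)C | intermediate
19 | {(2S)-5-methyl-2-[2-(triethylsilyloxy)propan-2-yl]hex-4-en-1-yl}zinc iodide | CC(C)=CC[C@H](C[Zn]I)C(C)(C)O[Si](CC)(CC)CC | intermediate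
20 | 1-{3-[(2R)-5-methyl-2-(2-triethylsilyloxypropan-2-yl)hex-4-en-1-yl]-4,6-bis(triisopropylsilyloxy)-2-[2,4,6-tris(tert-butyldimethylsilyloxy)benzyloxy]phenyl}ethanone | CC(C)=CC[C@H](Cc1c(O[Si](C(C)C)(C(C)C)C(C)C)cc(O[Si](C(C)C)(C(C)C)C(C)C)c(C(C)=O)c1OCc1c(O[Si](C)(C)C(C)(C)C)cc(O[Si](C)(C)C(C)(C)C)cc1O[Si](C)(C)C(C)(C)C)C(C)(C)O[Si](CC)(CC)CC | intermediate
21 | lithium enolate of 20 | CC(C)=CC[C@H](Cc1c(O[Si](C(C)C)(C(C)C)C(C)C)cc(O[Si](C(C)C)(C(C)C)C(C)C)c(C(=C)O[Li])c1OCc1c(O[Si](C)(C)C(C)(C)C)cc(O[Si](C)(C)C(C)(C)C)cc1O[Si](C)(C)C(C)(C)C)C(C)(C)O[Si](CC)(CC)CC | intermediate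
22 | 4,4,4-trifluoro-1-aryl-butane-1,3-dione derived from 20 (aryl as in 20) | CC(C)=CC[C@H](Cc1c(O[Si](C(C)C)(C(C)C)C(C)C)cc(O[Si](C(C)C)(C(C)C)C(C)C)c(C(=O)CC(=O)C(F)(F)F)c1OCc1c(O[Si](C)(C)C(C)(C)C)cc(O[Si](C)(C)C(C)(C)C)cc1O[Si](C)(C)C(C)(C)C)C(C)(C)O[Si](CC)(CC)CC | intermediate
23 | 2-diazo-1-{3-[(2R)-5-methyl-2-(2-triethylsilyloxypropan-2-yl)hex-4-en-1-yl]-4,6-bis(triisopropylsilyloxy)-2-[2,4,6-tris(tert-butyldimethylsilyloxy)benzyloxy]phenyl}ethanone | CC(C)=CC[C@H](Cc1c(O[Si](C(C)C)(C(C)C)C(C)C)cc(O[Si](C(C)C)(C(C)C)C(C)C)c(C(=O)C=[N+]=[N-])c1OCc1c(O[Si](C)(C)C(C)(C)C)cc(O[Si](C)(C)C(C)(C)C)cc1O[Si](C)(C)C(C)(C)C)C(C)(C)O[Si](CC)(CC)CC | intermediate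
24 | (2S)-8-[(2R)-5-methyl-2-(2-triethylsilyloxypropan-2-yl)hex-4-en-1-yl]-5,7-bis(triisopropylsilyloxy)-2-[2,4,6-tris(tert-butyldimethylsilyloxy)phenyl]chroman-4-one | CC(C)=CC[C@H](Cc1c(O[Si](C(C)C)(C(C)C)C(C)C)cc(O[Si](C(C)C)(C(C)C)C(C)C)c2c1O[C@H](c1c(O[Si](C)(C)C(C)(C)C)cc(O[Si](C)(C)C(C)(C)C)cc1O[Si](C)(C)C(C)(C)C)CC2=O)C(C)(C)O[Si](CC)(CC)CC | intermediate
25 | (2S)-5,7-dihydroxy-8-[(2R)-2-(2-hydroxypropan-2-yl)-5-methylhex-4-en-1-yl]-2-(2,4,6-trihydroxyphenyl)chroman-4-one | CC(C)=CC[C@H](Cc1c(O)cc(O)c2c1O[C@H](c1c(O)cc(O)cc1O)CC2=O)C(C)(C)O | target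

Total step count: 15. Longest linear sequence: 10 steps (steps 1–6, then 12–15, counted from 1).

Steps most likely to fail

Step 14. Attack of O1 on the carbene followed by migration of the electron-rich benzyl group may outrun C–H insertion. Discrimination between the two benzylic hydrogens may also be weak in so crowded a pocket. The fallback closes ring C at O1–C2 instead; it sets out from 17 and 13 and comes back to the route at 24. Ketone 17 and aldehyde 13 are condensed under pyrrolidine catalysis in MeCN (Claisen–Schmidt condensation) to (E)-1-[2-hydroxy-3-iodo-4,6-bis(triisopropylsilyloxy)phenyl]-3-[2,4,6-tris(tert-butyldimethylsilyloxy)phenyl]prop-2-en-1-one F1. A quinidine- or quinine-derived bifunctional thiourea, as the single pseudoenantiomer required, then promotes the enantioselective intramolecular oxa-Michael addition of O1 to C2, giving (2S)-8-iodo-5,7-bis(triisopropylsilyloxy)-2-[2,4,6-tris(tert-butyldimethylsilyloxy)phenyl]chroman-4-one F2. Negishi coupling of F2 with zinc reagent 19 under the catalyst of step 12 attaches the chain and gives 24. From that point any (2R) material is a diastereomer and can be separated.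

Step 11. The activated benzylic alcohol may ionise and alkylate another ring B (self-condensation), or the chelated, doubly flanked phenol may react too slowly with the oxyphosphonium salt. The fallback avoids any activated benzylic alcohol; it sets out from 13 (with 17) and comes back at 18. Aldehyde 13 is condensed with 4-methylbenzenesulfonohydrazide to N'-[2,4,6-tris(tert-butyldimethylsilyloxy)benzylidene]-4-methylbenzenesulfonohydrazide F3. Heating F3 with K2CO3 and phenol 17 in dioxane releases 2-(diazomethyl)-1,3,5-tris(tert-butyldimethylsilyloxy)benzene F4 (Bamford–Stevens reaction). F4 is protonated by the acidic phenol and captured at its oxygen with loss of nitrogen, giving 18 (metal-free reductive etherification of a tosylhydrazone).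

Step 12. Oxidative addition and transmetalation at an iodide flanked by two bulky ethers may be slow. This leaves room for protodeiodination, β-hydride elimination and zinc-salt-induced loss of the acid-sensitive benzyl ether. The fallback reverses the order of the two unions; it sets out from 17 and 19 and comes back at 20. The free iodophenol 17, whose iodine has only a small hydroxyl group on one side, is coupled with 19 under Pd(OAc)2/SPhos, a catalyst system under which organozinc reagents tolerate acidic O–H groups. This gives 1-{2-hydroxy-3-[(2R)-5-methyl-2-(2-triethylsilyloxypropan-2-yl)hex-4-en-1-yl]-4,6-bis(triisopropylsilyloxy)phenyl}ethanone F5. Mitsunobu etherification of F5 with alcohol 14 (PPh3, DIAD, toluene) then gives 20, so the benzyl ether never meets zinc salts.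

Further compounds
F1 | step 14 | (E)-1-[2-hydroxy-3-iodo-4,6-bis(triisopropylsilyloxy)phenyl]-3-[2,4,6-tris(tert-butyldimethylsilyloxy)phenyl]prop-2-en-1-one | O=C(/C=C/c1c(O[Si](C)(C)C(C)(C)C)cc(O[Si](C)(C)C(C)(C)C)cc1O[Si](C)(C)C(C)(C)C)c1c(O)c(I)c(O[Si](C(C)C)(C(C)C)C(C)C)cc1O[Si](C(C)C)(C(C)C)C(C)C
F2 | step 14 | (2S)-8-iodo-5,7-bis(triisopropylsilyloxy)-2-[2,4,6-tris(tert-butyldimethylsilyloxy)phenyl]chroman-4-one | Ic1c(O[Si](C(C)C)(C(C)C)C(C)C)cc(O[Si](C(C)C)(C(C)C)C(C)C)c2c1O[C@H](c1c(O[Si](C)(C)C(C)(C)C)cc(O[Si](C)(C)C(C)(C)C)cc1O[Si](C)(C)C(C)(C)C)CC2=O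
F3 | step 11 | N'-[2,4,6-tris(tert-butyldimethylsilyloxy)benzylidene]-4-methylbenzenesulfonohydrazide | Cc1ccc(cc1)S(=O)(=O)N/N=C/c1c(O[Si](C)(C)C(C)(C)C)cc(O[Si](C)(C)C(C)(C)C)cc1O[Si](C)(C)C(C)(C)C
F4 | step 11 | 2-(diazomethyl)-1,3,5-tris(tert-butyldimethylsilyloxy)benzene | [N-]=[N+]=Cc1c(O[Si](C)(C)C(C)(C)C)cc(O[Si](C)(C)C(C)(C)C)cc1O[Si](C)(C)C(C)(C)C
F5 | step 12 | 1-{2-hydroxy-3-[(2R)-5-methyl-2-(2-triethylsilyloxypropan-2-yl)hex-4-en-1-yl]-4,6-bis(triisopropylsilyloxy)phenyl}ethanone | CC(C)=CC[C@H](Cc1c(O[Si](C(C)C)(C(C)C)C(C)C)cc(O[Si](C(C)C)(C(C)C)C(C)C)c(C(C)=O)c1O)C(C)(C)O[Si](CC)(CC)CC
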